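**Plan**

- Retrosynthesis: the C5 phenol is masked as a benzyl ether; the C2–CH3 bond is cut back to a 2-ethoxy acetal; the pyran bonds C3–C4 and O1–C2 are then cut together to an o-quinone methide and ethyl vinyl ether; the methide precursor, a diaryl carbinol, is cut at the carbinol–naphthyl bond.
- Enabling feature: the pyran ring O1–C2–C3–C4 is fused to the resorcinol ring and its benzylic C4 carries the naphthyl group, so O1–C8a–C4a–C4 is a latent 1-oxadiene (o-quinone methide) and C2–C3 the two carbons of an enol ether.
- Forward: lithiated 1-bromo-4,5-dimethoxynaphthalene is joined to mono-benzylated 2,6-dihydroxybenzaldehyde; the pyran ring is closed onto the resorcinol ring by the [4+2] cycloaddition; methyl replaces ethoxy at C2; hydrogenolysis frees the phenol. The benzyl ether leaves a single free phenol, so the carbinol is an ordinary o-hydroxybenzhydryl alcohol and only one quinone methide can form.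
- Stereochemistry: C4 (S) comes from the chiral phosphoric acid in the cycloaddition; C2 (R) comes from substrate control, methyl adding to the cyclic oxocarbenium ion anti to the C4 naphthyl group (2,4-trans).

Key step: step 4

Assumption: the sense of induction of the phosphoric acid in step 4, and of the auxiliary named in the fallback for that step, cannot be predicted with certainty for this hindered 1-naphthyl o-quinone methide; the (R)-catalyst and the (1S,2R)-auxiliary are working choices, and the mirror-image reagent would be taken if a trial run shows the opposite sense at C4.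

**Route**

Step 1
Reactants: 1 1,8-dimethoxynaphthalene
Product: 2 1-bromo-4,5-dimethoxynaphthalene
Conditions: N-bromosuccinimide (1.0 equiv), MeCN, 0 °C to rt
Reagents that add atoms: N-bromosuccinimide, O=C1CCC(=O)N1Br
Why: Electrophilic aromatic bromination of the activated naphthalene should occur at the alpha position para to a methoxy group (C4), and one equivalent of reagent should stop at the monobromide.

Step 2
Reactants: 3 2,6-dihydroxybenzaldehyde
Product: 4 2-(benzyloxy)-6-hydroxybenzaldehyde
Conditions: BnBr (1.0 equiv), K2CO3 (1.1 equiv), acetone, reflux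
Reagents that add atoms: benzyl bromide, BrCc1ccccc1
Why: Williamson ether synthesis; after the first O-benzylation the remaining phenol is held in a hydrogen bond to the formyl oxygen and is much less nucleophilic, so one equivalent of benzyl bromide should give mainly the mono-ether.

Step 3
Reactants: 2 1-bromo-4,5-dimethoxynaphthalene; 4 2-(benzyloxy)-6-hydroxybenzaldehyde
Product: 6 rac-[2-(benzyloxy)-6-hydroxyphenyl](4,5-dimethoxynaphthalen-1-yl)methanol, via aryllithium 5 (not isolated)
Conditions: 2 (2.3 equiv), n-BuLi (2.2 equiv), THF, −78 °C; then 4, −78 to 0 °C; aq. NH4Cl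
Reagents that add atoms: none
Why: Bromine–lithium exchange gives aryllithium 5, which adds 1,2 to the formyl group of 4 (a first equivalent is spent on the phenol and returns 1), a routine way to o-hydroxybenzhydryl alcohols; the new carbinol centre needs no control because step 4 planarises it.

Step 4
Reactants: 6 rac-[2-(benzyloxy)-6-hydroxyphenyl](4,5-dimethoxynaphthalen-1-yl)methanol; 7 ethyl vinyl ether
Product: 9 (2R,4S)-5-(benzyloxy)-4-(4,5-dimethoxynaphthalen-1-yl)-2-ethoxychromane, via o-quinone methide 8 (not isolated)
Conditions: (R)-3,3'-bis(2,4,6-triisopropylphenyl)-1,1'-binaphthyl-2,2'-diyl hydrogen phosphate (5 mol %), 7 (5 equiv), 4 Å MS, toluene, 0 °C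
Reagents that add atoms: none
Why: The phosphoric acid assists loss of water from the benzylic carbinol of 6 to give o-quinone methide 8, which stays hydrogen-bonded to the chiral phosphate through its carbonyl oxygen; the nucleophilic CH2 terminus of 7 then bonds to the methide carbon (C3–C4) while the carbonyl oxygen closes onto the oxygen-bearing alkene carbon (O1–C2) in a concerted but asynchronous inverse-electron-demand oxa-[4+2] cycloaddition. The closest known reaction type is the chiral-phosphoric-acid-catalysed hetero-Diels–Alder reaction of o-hydroxybenzhydryl alcohols with enol ethers, enamides and vinyl sulfides. The six-membered pyran ring is closed by the cycloaddition itself, its last bond (O1–C2) arising from attack of the quinone methide oxygen on the developing oxocarbenium carbon. C4 is set under catalyst control, the phosphate bound at the quinone methide oxygen covering one face of the methide carbon, and C2 arises cis to C4 through the endo approach of the ethoxy group but is re-formed in step 5, so its purity does not matter. The step needs regioselectivity, secured by the polarity match of the two components, and enantiofacial selectivity, helped by 6 carrying only one free phenol (the other is benzylated) so that a single o-quinone methide with a single catalyst-binding oxygen can form. Racemic 6 is acceptable because its carbinol centre becomes planar in 8.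

Step 5
Reactants: 9 (2R,4S)-5-(benzyloxy)-4-(4,5-dimethoxynaphthalen-1-yl)-2-ethoxychromane
Product: 11 (2R,4S)-5-(benzyloxy)-4-(4,5-dimethoxynaphthalen-1-yl)-2-methylchromane, via oxocarbenium triflate 10 (not isolated)
Conditions: AlMe3 (4 equiv), CH2Cl2, −78 °C; then Me3SiOTf (1.2 equiv), −78 to −40 °C; aq. potassium sodium tartrate
Reagents that add atoms: trimethylaluminium, C[Al](C)C
Why: Lewis-acid-mediated substitution of a cyclic O,O-acetal by an organoaluminium nucleophile (C-glycosylation-type methylation): Me3SiOTf removes the ethoxy group to give the free oxocarbenium ion 10, whose C4 naphthyl group sits pseudoaxial to avoid the peri benzyloxy group at C5, so methyl should be delivered to C2 on the opposite face and the 2,4-trans (2R) chromane should result whatever the C2 configuration of 9.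

Step 6
Reactants: 11 (2R,4S)-5-(benzyloxy)-4-(4,5-dimethoxynaphthalen-1-yl)-2-methylchromane
Product: 12 cladonaphchrom A, (2R,4S)-4-(4,5-dimethoxynaphthalen-1-yl)-2-methylchroman-5-ol
Conditions: H2 (1 atm), 10% Pd/C, EtOAc–MeOH, rt
Reagents that add atoms: none
Why: Hydrogenolysis of the benzyl aryl ether over Pd/C; the methyl ethers, the naphthalene and the non-benzylic pyran C–O bond should be inert under these mild conditions and no stereocentre is touched.

**Compound list**

1 | 1,8-dimethoxynaphthalene | COc1cccc2cccc(OC)c12 | starting material
2 | 1-bromo-4,5-dimethoxynaphthalene | COc1cccc2c(Br)ccc(OC)c12 | intermediate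
3 | 2,6-dihydroxybenzaldehyde | O=Cc1c(O)cccc1O | starting material
4 | 2-(benzyloxy)-6-hydroxybenzaldehyde | O=Cc1c(O)cccc1OCc1ccccc1 | intermediate
5 | (4,5-dimethoxynaphthalen-1-yl)lithium (formed in the flask) | [Li]c1ccc(OC)c2c(OC)cccc12 | intermediate
6 | rac-[2-(benzyloxy)-6-hydroxyphenyl](4,5-dimethoxynaphthalen-1-yl)methanol | COc1cccc2c(C(O)c3c(O)cccc3OCc3ccccc3)ccc(OC)c12 | intermediate
7 | ethyl vinyl ether | C=COCC | starting material
8 | 5-(benzyloxy)-6-[(4,5-dimethoxynaphthalen-1-yl)methylidene]cyclohexa-2,4-dien-1-one (o-quinone methide, formed in the flask) | COc1cccc2c(C=C3C(=O)C=CC=C3OCc3ccccc3)ccc(OC)c12 | intermediate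
9 | (2R,4S)-5-(benzyloxy)-4-(4,5-dimethoxynaphthalen-1-yl)-2-ethoxychromane (2,4-cis acetal) | COc1cccc2c([C@@H]3C[C@H](OCC)Oc4cccc(OCc5ccccc5)c43)ccc(OC)c12 | intermediate
10 | (4S)-5-(benzyloxy)-4-(4,5-dimethoxynaphthalen-1-yl)-3,4-dihydrochromenylium trifluoromethanesulfonate (formed in the flask) | COc1cccc2c([C@@H]3CC=[O+]c4cccc(OCc5ccccc5)c43)ccc(OC)c12.[O-]S(=O)(=O)C(F)(F)F | intermediate
11 | (2R,4S)-5-(benzyloxy)-4-(4,5-dimethoxynaphthalen-1-yl)-2-methylchromane (2,4-trans) | COc1cccc2c([C@@H]3C[C@@H](C)Oc4cccc(OCc5ccccc5)c43)ccc(OC)c12 | intermediate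
12 | cladonaphchrom A, (2R,4S)-4-(4,5-dimethoxynaphthalen-1-yl)-2-methylchroman-5-ol | COc1cccc2c([C@@H]3C[C@@H](C)Oc4cccc(O)c43)ccc(OC)c12 | target

**Count and risks**

Total steps: 6. Longest linear sequence: 5 steps (1 → 2 → 6 → 9 → 11 → 12, or equally 3 → 4 → 6 → 9 → 11 → 12).

Steps most likely to fail:

Step 4. The bulky 1-naphthyl group next to the benzyloxy group may twist the o-quinone methide so that the catalyst discriminates its two faces poorly. The acid may also consume the vinyl ether (hydrolysis by the water set free, oligomerisation) faster than the cycloaddition proceeds. The fallback moves stereocontrol from the catalyst to a chiral enol ether and generates the o-quinone methide under basic conditions. It sets out from 4 and 2. Aldehyde 4 is acylated with Boc2O (i-Pr2NEt, catalytic 4-(dimethylamino)pyridine, CH2Cl2) to 2-(benzyloxy)-6-[(tert-butoxycarbonyl)oxy]benzaldehyde F1. Bromide 2 and Mg turnings in THF give (4,5-dimethoxynaphthalen-1-yl)magnesium bromide F2. Commercial (1S,2R)-2-phenylcyclohexanol is vinylated by Hg(OAc)2-catalysed exchange with 7 to [(1R,2S)-2-(ethenyloxy)cyclohexyl]benzene F3. Addition of F2 to F1 at −78 °C in the presence of excess F3, then warming, should move the carbonate group onto the new magnesium alkoxide and expel tert-butyl carbonate, giving the same o-quinone methide 8. Its endo [4+2] cycloaddition to F3, on the face left open by the auxiliary, should give (2R,4S)-5-(benzyloxy)-4-(4,5-dimethoxynaphthalen-1-yl)-2-{[(1S,2R)-2-phenylcyclohexyl]oxy}chromane F4. Under the conditions of step 5, F4 should lose the auxiliary alcohol and give 11, where the route is rejoined.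

Step 5. The oxocarbenium ion may lose the C3 proton to give a 4H-chromene. It may be captured internally by the electron-rich peri carbon of the naphthalene (para to a methoxy group), closing a bridged ring. It may also take up methyl with poor facial selectivity. The fallback makes the O1–C2 bond by an invertive substitution at a defined secondary carbinol instead of by addition to a cation. It sets out from 9. Mild aqueous acid (pyridinium p-toluenesulfonate, acetone–water) should hydrolyse the acetal to (4S)-5-(benzyloxy)-4-(4,5-dimethoxynaphthalen-1-yl)chroman-2-ol F5. Excess MeMgBr in THF should add to its open hydroxy-aldehyde form to give (4S)-4-[2-(benzyloxy)-6-hydroxyphenyl]-4-(4,5-dimethoxynaphthalen-1-yl)butan-2-ol F6 as a pair of C2 epimers, no useful selectivity being expected. Chromatography should provide (2S,4S)-4-[2-(benzyloxy)-6-hydroxyphenyl]-4-(4,5-dimethoxynaphthalen-1-yl)butan-2-ol F7. Intramolecular Mitsunobu etherification (PPh3, diisopropyl azodicarboxylate, THF) should then close the pyran ring with inversion at C2 to give 11, where the route is rejoined.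

Step 3. Once the phenol is deprotonated the aldehyde is a deactivated, poorly soluble lithium phenoxide, so the addition may stall, and a full extra equivalent of the aryllithium is spent as base. The fallback masks the phenol with a group that comes off without acid. It sets out from 4. Allyl bromide and K2CO3 in DMF should give 2-(allyloxy)-6-(benzyloxy)benzaldehyde F8. One equivalent of 5 should add at −78 °C to give rac-[2-(allyloxy)-6-(benzyloxy)phenyl](4,5-dimethoxynaphthalen-1-yl)methanol F9. Pd(PPh3)4-catalysed allyl transfer to morpholine in THF at room temperature should free the phenol and give 6, where the route is rejoined.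

**Further compounds**

F1 | step 4 | 2-(benzyloxy)-6-[(tert-butoxycarbonyl)oxy]benzaldehyde | O=Cc1c(OC(=O)OC(C)(C)C)cccc1OCc1ccccc1
F2 | step 4 | (4,5-dimethoxynaphthalen-1-yl)magnesium bromide | Br[Mg]c1ccc(OC)c2c(OC)cccc12
F3 | step 4 | [(1R,2S)-2-(ethenyloxy)cyclohexyl]benzene | C=CO[C@H]1CCCC[C@@H]1c1ccccc1
F4 | step 4 | (2R,4S)-5-(benzyloxy)-4-(4,5-dimethoxynaphthalen-1-yl)-2-{[(1S,2R)-2-phenylcyclohexyl]oxy}chromane | COc1cccc2c([C@@H]3C[C@H](O[C@H]5CCCC[C@@H]5c5ccccc5)Oc4cccc(OCc6ccccc6)c43)ccc(OC)c12
F5 | step 5 | (4S)-5-(benzyloxy)-4-(4,5-dimethoxynaphthalen-1-yl)chroman-2-ol (anomer mixture) | COc1cccc2c([C@@H]3CC(O)Oc4cccc(OCc5ccccc5)c43)ccc(OC)c12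
F6 | step 5 | (4S)-4-[2-(benzyloxy)-6-hydroxyphenyl]-4-(4,5-dimethoxynaphthalen-1-yl)butan-2-ol (C2 epimer mixture) | COc1cccc2c([C@H](CC(C)O)c3c(O)cccc3OCc3ccccc3)ccc(OC)c12
F7 | step 5 | (2S,4S)-4-[2-(benzyloxy)-6-hydroxyphenyl]-4-(4,5-dimethoxynaphthalen-1-yl)butan-2-ol | COc1cccc2c([C@H](C[C@H](C)O)c3c(O)cccc3OCc3ccccc3)ccc(OC)c12
F8 | step 3 | 2-(allyloxy)-6-(benzyloxy)benzaldehyde | O=Cc1c(OCC=C)cccc1OCc1ccccc1
F9 | step 3 | rac-[2-(allyloxy)-6-(benzyloxy)phenyl](4,5-dimethoxynaphthalen-1-yl)methanol | COc1cccc2c(C(O)c3c(OCC=C)cccc3OCc3ccccc3)ccc(OC)c12
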